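## Analysis of the target

Target 8 is a flavan, a chroman in which benzene ring A is fused to the dihydropyran ring C (O1, C2, C3, C4, C4a, C8a) and ring B, a 3,4,5-trimethoxyphenyl group, sits on C2; ring A carries methoxy groups at C7 and C8, so O1 lies between the ring fusion and a methoxy-bearing carbon. The only stereocentre is C2 (S), which is benzylic to ring B and is the ether carbon of ring C; with no second centre to relay from, its configuration must come from a catalyst or reagent. C3 and C4 are plain methylenes and C4 bears no oxygen, so any route through a chalcone, flavanone or flavone oxidation level carries a carbonyl that must later be removed. The sensitive element is the C2–O1 bond, a benzylic aryl alkyl ether next to an electron-rich ring B: strong Brønsted or Lewis acids can ionise it, which opens ring C and racemises C2, and hydrogenolysis can cleave it. The five aryl methyl ethers also exclude demethylating Lewis acids. The difficulty is therefore to set one isolated stereocentre in few steps, without redox corrections at C4 and without exposing C2 to ionising conditions afterwards. The strategy rests on the substitution at C2, which carries O1, C1′ of ring B and the C3 methylene. Once the O1–C8a aryl ether is opened, C2 is a secondary benzylic carbinol, the pattern left by a ring B aryl aldehyde that has taken up a two-carbon homobenzyl nucleophile (C3–C4) attached to ring A at C4a.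

## Retrosynthetic reasoning

**O1–C8a.** Ring C of 8 is opened at the aryl–oxygen bond, not at C2–O1, which leads to the bromo alcohol 7 with bromine at the future C8a. Cutting here leaves all four bonds at C2 untouched in the forward ring closure, so the configuration of 7 passes unchanged into 8. The forward reaction is an intramolecular O-arylation of a secondary alkoxide under Pd(OAc)2 with a bulky biaryl phosphine and a carbonate base. This turns a heterocycle problem into an acyclic carbinol problem and avoids acid at the benzylic ether.

**C2–C3.** The carbinol 7 is cut between the stereocentre and the adjacent methylene, giving the ring B aldehyde 6 and the homobenzyl zinc reagent 5. This is the only C–C bond at C2 whose cleavage yields an aromatic, non-enolisable aldehyde as electrophile, and it divides the molecule into two ten-carbon halves. Cutting C2–C1′ instead would call for aryl transfer to an enolisable 3-arylpropanal, and cutting C3–C4 or C4–C4a would leave the stereocentre to be set separately. The forward step must form the bond and choose the carbonyl face in one operation, under the catalyst formed from Ti(OiPr)4 and a chiral bis-sulfonamide, and must tolerate the aryl bromide needed for the ring closure; an sp3 carbon–zinc bond meets that condition. In 5 the second ligand on zinc is a trimethylsilylmethyl group, which is not transferred to aldehydes. A zinc reagent carrying two ring A groups would deliver one and lose the other on work-up; with the silylmethyl spectator each molecule of the ring A fragment is available for the bond formation.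

**C–Zn back to the alkene.** The organozinc 5 is traced through the alkyl(ethyl)zinc 4 and the primary alkylborane 3 to the styrene 2. The C3–C4 unit is thus a vinyl group that takes up hydrogen at the benzylic carbon and boron, then zinc, at the terminal carbon. Hydroboration with a dialkylborane, boron-to-zinc exchange and exchange of the remaining ethyl group for the silylmethyl ligand run in one flask and give a salt-free reagent. The titanium catalyst needs this, and a zinc insertion into an alkyl halide would not supply it directly.

**C=C.** The styrene 2 comes from methylenation of the commercial aldehyde 1. Compound 1 already carries the full ring A pattern: bromine between the formyl-bearing carbon and a methoxy group, which map onto C8a, C4a and C8, with the second methoxy at the future C7.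

## Alternatives that were turned down

**Alternative 1:** Ring C is dismantled at C4a–C4, C4–C3 and O1–C2, leading to 6-iodo-2,3-dimethoxyphenol (A2), 5-ethynyl-1,2,3-trimethoxybenzene (A3) and carbon monoxide (A4).
- Forward key step: PdCl2(PPh3)2 would couple A2, A4 and A3 to an ynone, and the phenol would then add 6-endo to give the flavone 7,8-dimethoxy-2-(3,4,5-trimethoxyphenyl)-4H-chromen-4-one (A1).
- For: one flask forms two C–C bonds, one C–O bond and ring C from simple pieces. On skeletal bonds per step it is stronger than the chosen route.
- Against: A1 is flat and at the wrong oxidation level. C2 would have to be created afterwards by enantioselective reduction of the C2=C3 bond of a vinylogous ester, a poorly reactive substrate class with few effective catalysts. The C4 carbonyl would then have to be removed at a 4-oxo stage that racemises by ring opening. The annulation also competes with 5-exo closure and with non-carbonylative coupling, and it needs a toxic gas.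
- Comparison: at least three steps follow the key step, and the stereocentre would be set late by the least reliable of them. The chosen route builds fewer bonds in its key step but sets C2 in that step, at the final oxidation level.

**Alternative 2:** The C2–C1′ bond is cut, giving 7,8-dimethoxy-4H-chromen-4-one (A6) and (3,4,5-trimethoxyphenyl)boronic acid (A7).
- Forward key step: Pd(OCOCF3)2 with a chiral pyridine–oxazoline ligand would transfer the aryl group from A7 to C2 of A6, giving (2S)-7,8-dimethoxy-2-(3,4,5-trimethoxyphenyl)chroman-4-one (A5).
- For: the partners are bench-stable and no fragment is used in excess. Ring C is already in place, and the stereocentre is formed in the joining step. On handling and operational simplicity it is at least as strong as the chosen route.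
- Against: A5 keeps the C4 carbonyl. Its removal costs two further steps, reduction to the benzylic alcohol and then deoxygenation, and the acidic silane or hydrogenolytic conditions for this also threaten the C2–O1 bond. A5 can open by retro-oxa-Michael reaction under acid or base, which racemises C2. A6 is a weak acceptor, because the C7 methoxy group donates into the carbonyl, so protodeboronation of the electron-rich A7 would compete.
- Comparison: the step count is similar. The chosen route never introduces a C4 oxygen and keeps C2 as a configurationally robust carbinol until a base-mediated closure.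

**Alternative 3:** The C4–C4a bond is cut, leading to the aryl propargyl ether 5-[(1S)-1-(2,3-dimethoxyphenoxy)prop-2-yn-1-yl]-1,2,3-trimethoxybenzene (A9).
- Forward key step: Ph3PAuNTf2 would activate the terminal alkyne of A9 and the ring A carbon para to the inner methoxy group would attack 6-endo. This gives (2S)-7,8-dimethoxy-2-(3,4,5-trimethoxyphenyl)-2H-chromene (A8), which hydrogenation of C3=C4 would convert into 8.
- For: the cyclisation under Ph3PAuNTf2 is mild and forms no stereocentre. Only one ortho position of ring A is free and it is electronically activated. No C4 oxygen has to be removed. The cyclisation itself is probably more dependable than an enantioselective organozinc addition.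
- Against: the configuration must survive two activated positions. Making A9 requires etherification at a benzylic and propargylic carbon with an ortho-substituted phenol, where ionisation erodes the configuration. In A8, C2 is benzylic, allylic and an ether carbon, so traces of acid, Ph3PAuNTf2 or reversible electrocyclic ring opening can scramble it. The final hydrogenation also risks hydrogenolysis of the C2–O1 bond.
- Comparison: the step count is about equal. The chosen route sets C2 in the convergent step and never activates it again.

Key step: step 3

Assumption on the sense of induction: the (1R,2R)-bis(triflamide) ligand is taken to deliver the alkyl group to the Si face of an aryl aldehyde, as in the ethylation of benzaldehyde to the S alcohol. If the sense proved opposite, the (1S,2S)-ligand would be used with no other change.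

Assumption on the reagent: (Me3SiCH2)2Zn is used as a distilled, salt-free liquid, bought or made from Me3SiCH2MgCl and ZnCl2.

## Route

Step 1
Reactants: 1 2-bromo-3,4-dimethoxybenzaldehyde
Product: 2 2-bromo-1-ethenyl-3,4-dimethoxybenzene (2-bromo-3,4-dimethoxystyrene)
Conditions: Ph3PCH3Br, KOtBu, THF, 0 °C to rt
Reagents that add atoms: methyltriphenylphosphonium bromide, C[P+](c1ccccc1)(c1ccccc1)c1ccccc1.[Br-]
Why: Wittig methylenation of a non-enolisable aryl aldehyde with the unstabilised methylene ylide should be clean; KOtBu is used instead of an alkyllithium so that bromine–lithium exchange at the aryl bromide cannot occur.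

Step 2
Reactants: 2 2-bromo-1-ethenyl-3,4-dimethoxybenzene
Product: 5 [2-(2-bromo-3,4-dimethoxyphenyl)ethyl](trimethylsilylmethyl)zinc, via 2-arylethyl(diethyl)borane 3 (not isolated), via 2-arylethyl(ethyl)zinc 4 (not isolated)
Conditions: Et2BH (from BH3·SMe2 + 2 Et3B), Et2O, 0 °C to rt; volatiles off; Et2Zn (neat, 3 equiv), 0 °C, 30 min; (Me3SiCH2)2Zn (0.6 equiv), rt; Et3B and Et2Zn off at ca. 10 mmHg, rt (repeated twice after adding toluene); residue taken up in toluene and used directly
Reagents that add atoms: diethylborane, CCBCC (supplies the BEt2 group of 3 and only hydrogen to 5); diethylzinc, CC[Zn]CC (supplies zinc and the ethyl group of 4); bis(trimethylsilylmethyl)zinc, C[Si](C)(C)C[Zn]C[Si](C)(C)C (supplies the CH2SiMe3 group of 5)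
Why: Anti-Markovnikov hydroboration of the styrene by a dialkylborane should place boron on the terminal carbon, helped by the ortho bromine and the para methoxy group, and boron–zinc exchange of the primary alkyldiethylborane 3 with Et2Zn then gives the alkyl(ethyl)zinc 4. Ligand redistribution of 4 with (Me3SiCH2)2Zn, pulled by evaporation of the volatile Et3B and Et2Zn, should leave the salt-free mixed diorganozinc 5, in which the CH2SiMe3 group is a ligand that is not transferred. The aryl bromide and the ethers are inert to all three reagents.

Step 3
Reactants: 5 [2-(2-bromo-3,4-dimethoxyphenyl)ethyl](trimethylsilylmethyl)zinc (about 1.6 equiv); 6 3,4,5-trimethoxybenzaldehyde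
Product: 7 (1S)-3-(2-bromo-3,4-dimethoxyphenyl)-1-(3,4,5-trimethoxyphenyl)propan-1-ol
Conditions: (1R,2R)-1,2-bis(trifluoromethanesulfonamido)cyclohexane (8 mol %), Ti(OiPr)4 (2 equiv), toluene, −20 °C; cold dilute aq. HCl
Reagents that add atoms: none
Why: Ti(OiPr)4 converts the bis-sulfonamide into a chiral, strongly Lewis acidic titanium bis(sulfonamido) complex; the 2-arylethyl group of 5 passes from zinc to titanium, aldehyde 6 binds to the chiral titanium centre and the alkyl group is delivered to one carbonyl face. The closest known reaction type is the addition of mixed primary alkyl(trimethylsilylmethyl)zincs to aromatic aldehydes catalysed by Ti(OiPr)4 and trans-1,2-bis(trifluoromethanesulfonamido)cyclohexane. No ring closes; the step forms the C2–C3 bond and joins the ring A and ring B halves. The new stereocentre C2 is controlled only by the twofold-symmetric ligand: the (1R,2R) enantiomer should direct the alkyl group to the Si face of the formyl group, which gives the S carbinol because the priorities are O > aryl > CH2 > H. The step needs enantioface selectivity, transfer of the 2-arylethyl group and not of the second ligand on zinc, alkyl transfer in preference to β-hydride reduction of the aldehyde, and reaction at C–Zn without touching C–Br. Face selectivity is served by the flat, non-enolisable aromatic aldehyde with two free ortho positions, the class this catalyst handles best, and the CH2SiMe3 group, which has no β-hydrogen and a hindered, silicon-stabilised carbon–zinc bond, stays on zinc. Low temperature and excess Ti(OiPr)4, which also releases the catalyst from the product alkoxide, favour alkyl transfer, and the aryl bromide is inert to alkylzincs when no late transition metal is present. The ligand-bound titanium species should react much faster than ligand-free titanium, and the organozinc alone does not add at −20 °C, so the racemic background should stay small.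

Step 4
Reactants: 7 (1S)-3-(2-bromo-3,4-dimethoxyphenyl)-1-(3,4,5-trimethoxyphenyl)propan-1-ol
Product: 8 (2S)-7,8-dimethoxy-2-(3,4,5-trimethoxyphenyl)chromane [(2S)-7,8,3′,4′,5′-pentamethoxyflavan]
Conditions: Pd(OAc)2 (5 mol %), rac-2-(di-tert-butylphosphino)-1,1′-binaphthyl (6 mol %), Cs2CO3, toluene, 80 °C
Reagents that add atoms: none
Why: Buchwald-type intramolecular C–O coupling: the aryl bromide adds oxidatively to zerovalent palladium, Cs2CO3 generates the palladium alkoxide, and the bulky di-tert-butyl biaryl phosphine should force C–O reductive elimination ahead of β-hydride elimination, closing the six-membered ring C at O1–C8a. No bond at C2 is broken, so the S configuration of 7 is retained in 8.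

## Compound list

1 | 2-bromo-3,4-dimethoxybenzaldehyde | O=Cc1ccc(OC)c(OC)c1Br | starting material
2 | 2-bromo-1-ethenyl-3,4-dimethoxybenzene | C=Cc1ccc(OC)c(OC)c1Br | intermediate
3 | [2-(2-bromo-3,4-dimethoxyphenyl)ethyl]diethylborane | CCB(CC)CCc1ccc(OC)c(OC)c1Br | intermediate (not isolated)
4 | [2-(2-bromo-3,4-dimethoxyphenyl)ethyl](ethyl)zinc | CC[Zn]CCc1ccc(OC)c(OC)c1Br | intermediate (not isolated)
5 | [2-(2-bromo-3,4-dimethoxyphenyl)ethyl](trimethylsilylmethyl)zinc | C[Si](C)(C)C[Zn]CCc1ccc(OC)c(OC)c1Br | intermediate
6 | 3,4,5-trimethoxybenzaldehyde | O=Cc1cc(OC)c(OC)c(OC)c1 | starting material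
7 | (1S)-3-(2-bromo-3,4-dimethoxyphenyl)-1-(3,4,5-trimethoxyphenyl)propan-1-ol | O[C@@H](CCc1ccc(OC)c(OC)c1Br)c1cc(OC)c(OC)c(OC)c1 | intermediate
8 | (2S)-7,8-dimethoxy-2-(3,4,5-trimethoxyphenyl)chromane | COc1cc([C@@H]2CCc3ccc(OC)c(OC)c3O2)cc(OC)c1OC | target

## Step count and risks

Total step count: 4. Longest linear sequence: 4 steps (1 → 2 → 5 → 7 → 8); aldehyde 6 enters at step 3.

**Step 3 (key step).** Facial selectivity or conversion may be insufficient, because aldehyde 6 is electron-rich and the transferred group is a functionalised homobenzyl carried by a mixed zinc reagent. β-Hydride transfer from the homobenzyl group could also reduce the aldehyde, and ethyl groups left on zinc after step 2 would be transferred competitively. The fallback sets out from 1 and returns at 7; it fixes C2 by ketone reduction instead of C–C addition. Claisen–Schmidt condensation of 1 with 1-(3,4,5-trimethoxyphenyl)ethan-1-one F1 (NaOH, EtOH) should give (2E)-3-(2-bromo-3,4-dimethoxyphenyl)-1-(3,4,5-trimethoxyphenyl)prop-2-en-1-one F2. Homogeneous hydrogenation of the C=C bond with RhCl(PPh3)3 and H2 spares the aryl bromide and the ketone and should give 3-(2-bromo-3,4-dimethoxyphenyl)-1-(3,4,5-trimethoxyphenyl)propan-1-one F3. Asymmetric transfer hydrogenation with RuCl[(S,S)-TsDPEN](p-cymene) in HCO2H/Et3N, the catalyst enantiomer that reduces acetophenone to the S alcohol, should then give 7.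

**Step 4.** β-Hydride elimination from the palladium alkoxide of the secondary benzylic alcohol would oxidise the carbinol and debrominate ring A. C–O reductive elimination from an electron-rich aryl palladium flanked by two ortho substituents is slow, which gives this side path time. The fallback sets out from 5 and 6 and returns at 8; it closes ring C at O1–C2 with inversion instead of at O1–C8a with retention. Step 3 run with the (1S,2S)-ligand should give (1R)-3-(2-bromo-3,4-dimethoxyphenyl)-1-(3,4,5-trimethoxyphenyl)propan-1-ol F4. Treatment with n-BuLi (2.2 equiv, THF, −78 °C) deprotonates the hydroxyl and exchanges bromine for lithium, and trapping with B(OMe)3 gives dimethyl {6-[(3R)-3-hydroxy-3-(3,4,5-trimethoxyphenyl)propyl]-2,3-dimethoxyphenyl}boronate F5. Oxidation in the same flask (NaOH, H2O2) should give 6-[(3R)-3-hydroxy-3-(3,4,5-trimethoxyphenyl)propyl]-2,3-dimethoxyphenol F6. Mitsunobu cyclisation (PPh3, DIAD, THF, 0 °C) then lets the phenol displace the activated benzylic oxygen with inversion, giving 8. The weak point of this path is partial ionisation at the benzylic carbon during the Mitsunobu step.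

**Step 2.** Some boron may add at the benzylic carbon. The boron–zinc exchange or the removal of Et3B and Et2Zn may be incomplete, which leaves ethyl groups on zinc that transfer in step 3. Partial loss of (Me3SiCH2)2Zn on evaporation would shift the ligand distribution on zinc, which costs efficiency of ring A transfer but not selectivity. The fallback sets out from 2 and returns at 4; it reaches the carbon–zinc bond by iodine–zinc exchange of a purified alkyl iodide. Hydroboration with 9-BBN (THF) gives 9-[2-(2-bromo-3,4-dimethoxyphenyl)ethyl]-9-borabicyclo[3.3.1]nonane F7. Oxidation in the same flask (NaOH, H2O2) gives 2-(2-bromo-3,4-dimethoxyphenyl)ethan-1-ol F8, which can be purified by chromatography. I2, PPh3 and imidazole in CH2Cl2 give 2-bromo-1-(2-iodoethyl)-3,4-dimethoxybenzene F9. Neat Et2Zn with catalytic CuI at 50 °C should convert F9 into 4 with loss of iodoethane. Addition of (Me3SiCH2)2Zn and evaporation as in step 2 then give 5.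

## Further compounds

F1 | step 3 | 1-(3,4,5-trimethoxyphenyl)ethan-1-one | CC(=O)c1cc(OC)c(OC)c(OC)c1
F2 | step 3 | (2E)-3-(2-bromo-3,4-dimethoxyphenyl)-1-(3,4,5-trimethoxyphenyl)prop-2-en-1-one | COc1cc(C(=O)/C=C/c2ccc(OC)c(OC)c2Br)cc(OC)c1OC
F3 | step 3 | 3-(2-bromo-3,4-dimethoxyphenyl)-1-(3,4,5-trimethoxyphenyl)propan-1-one | COc1cc(C(=O)CCc2ccc(OC)c(OC)c2Br)cc(OC)c1OC
F4 | step 4 | (1R)-3-(2-bromo-3,4-dimethoxyphenyl)-1-(3,4,5-trimethoxyphenyl)propan-1-ol | O[C@H](CCc1ccc(OC)c(OC)c1Br)c1cc(OC)c(OC)c(OC)c1
F5 | step 4 | dimethyl {6-[(3R)-3-hydroxy-3-(3,4,5-trimethoxyphenyl)propyl]-2,3-dimethoxyphenyl}boronate | COB(OC)c1c(CC[C@@H](O)c2cc(OC)c(OC)c(OC)c2)ccc(OC)c1OC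
F6 | step 4 | 6-[(3R)-3-hydroxy-3-(3,4,5-trimethoxyphenyl)propyl]-2,3-dimethoxyphenol | O[C@H](CCc1ccc(OC)c(OC)c1O)c1cc(OC)c(OC)c(OC)c1
F7 | step 2 | 9-[2-(2-bromo-3,4-dimethoxyphenyl)ethyl]-9-borabicyclo[3.3.1]nonane | COc1ccc(CCB2C3CCCC2CCC3)c(Br)c1OC
F8 | step 2 | 2-(2-bromo-3,4-dimethoxyphenyl)ethan-1-ol | OCCc1ccc(OC)c(OC)c1Br
F9 | step 2 | 2-bromo-1-(2-iodoethyl)-3,4-dimethoxybenzene | ICCc1ccc(OC)c(OC)c1Br
A1 | alternative 1 | 7,8-dimethoxy-2-(3,4,5-trimethoxyphenyl)-4H-chromen-4-one | COc1cc(-c2cc(=O)c3ccc(OC)c(OC)c3o2)cc(OC)c1OC
A2 | alternative 1 | 6-iodo-2,3-dimethoxyphenol | Oc1c(I)ccc(OC)c1OC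
A3 | alternative 1 | 5-ethynyl-1,2,3-trimethoxybenzene | C#Cc1cc(OC)c(OC)c(OC)c1
A4 | alternative 1 | carbon monoxide | [C-]#[O+]
A5 | alternative 2 | (2S)-7,8-dimethoxy-2-(3,4,5-trimethoxyphenyl)chroman-4-one | COc1cc([C@@H]2CC(=O)c3ccc(OC)c(OC)c3O2)cc(OC)c1OC
A6 | alternative 2 | 7,8-dimethoxy-4H-chromen-4-one | COc1ccc2c(=O)ccoc2c1OC
A7 | alternative 2 | (3,4,5-trimethoxyphenyl)boronic acid | COc1cc(B(O)O)cc(OC)c1OC
A8 | alternative 3 | (2S)-7,8-dimethoxy-2-(3,4,5-trimethoxyphenyl)-2H-chromene | COc1cc([C@@H]2C=Cc3ccc(OC)c(OC)c3O2)cc(OC)c1OC
A9 | alternative 3 | 5-[(1S)-1-(2,3-dimethoxyphenoxy)prop-2-yn-1-yl]-1,2,3-trimethoxybenzene | COc1cc([C@H](C#C)Oc2cccc(OC)c2OC)cc(OC)c1OC
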